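Everything rests on the C1–C6 bond: the allylic carbinol C1(O)–C6(CH3)=C5 of ring A is read as the adduct of a C6 vinylmetal and a C1 aldehyde. One intramolecular Nozaki–Hiyama–Kishi reaction closes ring A last, delivers the trisubstituted C5=C6 alkene and creates the C1 stereocentre, on a ring B cycloheptanone that already holds the trans C3/C4 centres. The precursor is a 2,3-trans-disubstituted 4,4-dimethylcycloheptanone with a CH2CHO arm on C3 and a (Z)-2-iodopropenyl arm on C4, reached from 4,4-dimethylcyclohexenone by asymmetric conjugate alkenylation, alkylation and one-carbon ring expansion. Methyl addition at C11 and a Mitsunobu esterification with inversion at C1 complete the target.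

Key step: step 10

Remarks
- Skeleton locants used throughout: C1 ester CH, C2 CH2, C3 and C4 ring-fusion CH (C3 next to C11, C4 next to C7), C5=C6(CH3), C7 C(CH3)2, C8–C10 CH2, C11 C(CH3)OH. Ring A is C1–C6; ring B is C3, C4, C7–C11. The target is (1R,3R,4R,11R), trans-fused, with a pseudo-axial ester at C1 and an axial methyl at C11.
- Assumption: the sense of induction known for (S)-BINAP in conjugate additions to cyclohexenones is taken to hold for dienone 2; the mirror-image ligand would be used if the adduct proved to be the R isomer.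

Step 1
Reactants: 1 4,4-dimethylcyclohex-2-en-1-one
Product: 2 4,4-dimethylcyclohexa-2,5-dien-1-one
Conditions: DDQ, dioxane, reflux
Reagents that add atoms: none
Why: Quinone dehydrogenation of an enone to the cross-conjugated dienone; only the CH2–CH2 unit can be unsaturated because the γ-carbon is quaternary, and no stereocentre is involved.

Step 2
Reactants: 2 4,4-dimethylcyclohexa-2,5-dien-1-one; 3 (E)-prop-1-en-1-ylboronic acid
Product: 4 (S)-4,4-dimethyl-5-[(E)-prop-1-en-1-yl]cyclohex-2-en-1-one
Conditions: [Rh(OH)((S)-binap)]2 (cat.), dioxane/H2O 10:1, 35 °C, 2 in slight excess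
Reagents that add atoms: none
Why: Hayashi–Miyaura asymmetric conjugate addition: the alkenylrhodium–(S)-BINAP species adds to one of the two homotopic enone units of 2 from the face that gives (S)-3-substituted cyclohexanones, which sets the future C4 centre, while the limiting boronic acid and the added bulk beside the remaining enone should hold back a second addition.

Step 3
Reactants: 4 (S)-4,4-dimethyl-5-[(E)-prop-1-en-1-yl]cyclohex-2-en-1-one; 5 methyl bromoacetate
Product: 7 methyl 2-[(1R,6R)-5,5-dimethyl-2-oxo-6-[(E)-prop-1-en-1-yl]cyclohex-3-en-1-yl]acetate, via lithium dienolate 6 (not isolated)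
Conditions: LiN(i-Pr)2, THF, −78 °C; then 5, DMPU, −78 → −20 °C
Reagents that add atoms: none
Why: Kinetic α′-alkylation of a cyclohexenone enolate: the ring CH2 beside the carbonyl carries the only enolisable hydrogens, and the bromoacetate approaches dienolate 6 anti to the neighbouring propenyl group, giving the trans product (future C3 as R), which is also the epimer favoured by equilibration.

Step 4
Reactants: 7 methyl 2-[(1R,6R)-5,5-dimethyl-2-oxo-6-[(E)-prop-1-en-1-yl]cyclohex-3-en-1-yl]acetate
Product: 8 methyl 2-[(1R,6R)-5,5-dimethyl-2-oxo-6-[(E)-prop-1-en-1-yl]cyclohexyl]acetate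
Conditions: [(Ph3P)CuH]6, H2O, toluene, rt
Reagents that add atoms: none
Why: Copper hydride conjugate reduction: the phosphine-bound hydride attacks only the β-carbon of the enone and water protonates the copper enolate, so the isolated propenyl alkene, the ester and both stereocentres are untouched.

Step 5
Reactants: 8 methyl 2-[(1R,6R)-5,5-dimethyl-2-oxo-6-[(E)-prop-1-en-1-yl]cyclohexyl]acetate
Product: 10 methyl 2-[(1R,7R)-6,6-dimethyl-2-oxo-7-[(E)-prop-1-en-1-yl]cycloheptyl]acetate, via α-silyl ketone 9 (not isolated)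
Conditions: Me3SiCHN2, AlMe3, CH2Cl2, −78 → −20 °C; then 1 M HCl, THF, 0 °C
Reagents that add atoms: (trimethylsilyl)diazomethane, C[Si](C)(C)C=[N+]=[N-]
Why: Lewis-acid-promoted diazoalkane homologation (Tiffeneau–Demjanov-type ring expansion): the diazoalkane adds to the AlMe3-bound ketone and the less substituted α-CH2 migrates in preference to the tertiary α-carbon with loss of N2, after which acid removes the silyl group from 9; the stereocentres are not involved and the α-centre stays in its more stable trans form.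

Step 6
Reactants: 10 methyl 2-[(1R,7R)-6,6-dimethyl-2-oxo-7-[(E)-prop-1-en-1-yl]cycloheptyl]acetate
Product: 12 methyl 2-[(1R,7R)-7-formyl-6,6-dimethyl-2-oxocycloheptyl]acetate, via ozonide 11 (not isolated)
Conditions: O3, CH2Cl2, −78 °C; then PPh3, −78 °C → rt
Reagents that add atoms: ozone, O=[O+][O-]
Why: Ozonolysis with reductive work-up: the propenyl group is the only alkene present, so cleavage of ozonide 11 by PPh3 unmasks the C5 aldehyde directly, and the cold neutral conditions should avoid epimerisation of the α-centre.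

Step 7
Reactants: 12 methyl 2-[(1R,7R)-7-formyl-6,6-dimethyl-2-oxocycloheptyl]acetate
Product: 13 methyl 2-[(1R,7S)-7-[(Z)-2-iodoprop-1-en-1-yl]-6,6-dimethyl-2-oxocycloheptyl]acetate
Conditions: Ph3PEtI, n-BuLi, THF; I2, −78 °C; NaN(SiMe3)2, −20 °C; then 12, −78 °C
Reagents that add atoms: ethyltriphenylphosphonium iodide, CC[P+](c1ccccc1)(c1ccccc1)c1ccccc1.[I-]; iodine, II
Why: Stork–Zhao-type Wittig α-iodoethylidenation: the unstabilised iodo ylide reacts with the aldehyde under kinetic control through the cis oxaphosphetane, placing iodine cis to the ring carbon (Z), and at −78 °C it should discriminate the aldehyde from the hindered ketone and the ester.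

Step 8
Reactants: 13 methyl 2-[(1R,7S)-7-[(Z)-2-iodoprop-1-en-1-yl]-6,6-dimethyl-2-oxocycloheptyl]acetate
Product: 14 (2R,3S)-2-(2-hydroxyethyl)-3-[(Z)-2-iodoprop-1-en-1-yl]-4,4-dimethylcycloheptan-1-ol (both carbinol epimers)
Conditions: i-Bu2AlH, CH2Cl2, −78 → 0 °C; aqueous potassium sodium tartrate
Reagents that add atoms: none
Why: Hydride reduction: i-Bu2AlH reduces ester and ketone together without touching the iodoalkene, so the two carbonyl groups need not be differentiated, and the new carbinol centre is irrelevant because it is oxidised back in the next step.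

Step 9
Reactants: 14 (2R,3S)-2-(2-hydroxyethyl)-3-[(Z)-2-iodoprop-1-en-1-yl]-4,4-dimethylcycloheptan-1-ol
Product: 15 2-[(1R,7S)-7-[(Z)-2-iodoprop-1-en-1-yl]-6,6-dimethyl-2-oxocycloheptyl]acetaldehyde
Conditions: (COCl)2, DMSO, CH2Cl2, −78 °C; Et3N, −78 → −20 °C
Reagents that add atoms: none
Why: Swern oxidation: both hydroxyls are activated as alkoxysulfonium salts before base is added, so aldehyde and ketone are released together and lactol or lactone formation from the 1,4-diol is avoided, while the mild base leaves the trans C3/C4 centres in place.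

Step 10
Reactants: 15 2-[(1R,7S)-7-[(Z)-2-iodoprop-1-en-1-yl]-6,6-dimethyl-2-oxocycloheptyl]acetaldehyde
Product: 17 (2S,4aR,9aR)-2-hydroxy-3,5,5-trimethyl-1,2,4a,5,6,7,8,9a-octahydro-9H-benzo[7]annulen-9-one, via vinylchromium 16 (not isolated)
Conditions: CrCl2 (6 equiv), NiCl2 (2 mol %), degassed DMSO, rt, 0.01 M
Reagents that add atoms: none
Why: Zerovalent nickel formed in situ inserts into the C6–I bond with retention of the Z geometry, transmetallation to trivalent chromium gives vinylchromium 16, and this adds to the C1 aldehyde, the chromium alkoxide being hydrolysed at work-up. The closest known reaction type is the intramolecular Nozaki–Hiyama–Kishi vinylation of an aldehyde by an iodoalkene. Ring A closes in a 6-exo-trig mode at the aldehyde carbon, the Z-alkene already holding C4 and C1 cis on C5=C6. The new C1 stereocentre is controlled by the existing C3/C4 centres: in the chair-like transition state both ring B bonds are equatorial and the carbonyl oxygen stays near the plane of the alkene, within reach of the chromium on C6 and away from the axial C3–H, so it should end pseudo-equatorial (1S). The step needs selectivity for the aldehyde over the C11 ketone and no epimerisation at C3; organochromium reagents add far faster to aldehydes than to ketones, attack on C11 would need a strained five-membered closure, and the neutral conditions leave the ketone α-centre alone.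

Step 11
Reactants: 17 (2S,4aR,9aR)-2-hydroxy-3,5,5-trimethyl-1,2,4a,5,6,7,8,9a-octahydro-9H-benzo[7]annulen-9-one
Product: 18 (2S,4aR,9aR)-3,5,5-trimethyl-2-(triethylsilyloxy)-1,2,4a,5,6,7,8,9a-octahydro-9H-benzo[7]annulen-9-one
Conditions: Et3SiCl, imidazole, CH2Cl2, 0 °C → rt
Reagents that add atoms: chlorotriethylsilane, CC[Si](Cl)(CC)CC
Why: Silyl ether protection of a secondary alcohol, so that the hydroxyl neither consumes nor redirects the organometallic reagents of the next step.

Step 12
Reactants: 18 (2S,4aR,9aR)-3,5,5-trimethyl-2-(triethylsilyloxy)-1,2,4a,5,6,7,8,9a-octahydro-9H-benzo[7]annulen-9-one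
Product: 19 (2S,4aR,9R,9aR)-3,5,5,9-tetramethyl-2-(triethylsilyloxy)-2,4a,5,6,7,8,9,9a-octahydro-1H-benzo[7]annulen-9-ol
Conditions: MeAl(OAr)2 (3 equiv; Ar = 2,6-di-tert-butyl-4-methylphenyl; from AlMe3 and ArOH), toluene, −78 °C; then MeLi (3 equiv), −78 °C
Reagents that add atoms: methyllithium, [Li]C
Why: Amphiphilic carbonyl alkylation: the bulky aluminium phenoxide binds the C11 carbonyl oxygen and blocks the equatorial trajectory, so MeLi should add along the axial line on the face anti to C3–H, giving the axial methyl and equatorial hydroxyl (11R), and the hindered Lewis acid also suppresses enolisation.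

Step 13
Reactants: 19 (2S,4aR,9R,9aR)-3,5,5,9-tetramethyl-2-(triethylsilyloxy)-2,4a,5,6,7,8,9,9a-octahydro-1H-benzo[7]annulen-9-ol
Product: 20 (2S,4aR,9R,9aR)-3,5,5,9-tetramethyl-2,4a,5,6,7,8,9,9a-octahydro-1H-benzo[7]annulene-2,9-diol
Conditions: Bu4NF, THF, 0 °C → rt
Reagents that add atoms: none
Why: Fluoride-mediated desilylation: Si–F bond formation cleaves the secondary triethylsilyl ether, while the tertiary C11 alcohol and the alkene are inert.

Step 14
Reactants: 21 isovanillic acid (3-hydroxy-4-methoxybenzoic acid)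
Product: 23 3-(tert-butyldimethylsilyloxy)-4-methoxybenzoic acid, via bis-silylated acid 22 (not isolated)
Conditions: t-BuMe2SiCl (2.5 equiv), imidazole, DMF, rt; then AcOH/H2O/THF, rt
Reagents that add atoms: tert-butylchlorodimethylsilane, CC(C)(C)[Si](C)(C)Cl
Why: Exhaustive silylation followed by selective hydrolysis: the silyl ester of 22 is far more labile to aqueous acid than the aryl silyl ether, so the free acid with a masked phenol results.

Step 15
Reactants: 20 (2S,4aR,9R,9aR)-3,5,5,9-tetramethyl-2,4a,5,6,7,8,9,9a-octahydro-1H-benzo[7]annulene-2,9-diol; 23 3-(tert-butyldimethylsilyloxy)-4-methoxybenzoic acid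
Product: 24 (2R,4aR,9R,9aR)-9-hydroxy-3,5,5,9-tetramethyl-2,4a,5,6,7,8,9,9a-octahydro-1H-benzo[7]annulen-2-yl 3-(tert-butyldimethylsilyloxy)-4-methoxybenzoate
Conditions: PPh3, DIAD, toluene, 0 °C → rt
Reagents that add atoms: none
Why: Mitsunobu esterification: the alkoxyphosphonium ion of the secondary allylic C1 alcohol is displaced by the carboxylate in an SN2 reaction with inversion (1S to 1R, the pseudo-axial ester), the tertiary C11 alcohol being too hindered to be activated and SN2′ attack at C5 being blocked by the adjacent ring fusion.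

Step 16
Reactants: 24 (2R,4aR,9R,9aR)-9-hydroxy-3,5,5,9-tetramethyl-2,4a,5,6,7,8,9,9a-octahydro-1H-benzo[7]annulen-2-yl 3-(tert-butyldimethylsilyloxy)-4-methoxybenzoate
Product: 25 (2R,4aR,9R,9aR)-9-hydroxy-3,5,5,9-tetramethyl-2,4a,5,6,7,8,9,9a-octahydro-1H-benzo[7]annulen-2-yl 3-hydroxy-4-methoxybenzoate (CNP0210711.2)
Conditions: Bu4NF, AcOH, THF, 0 °C
Reagents that add atoms: none
Why: Fluoride cleavage of an aryl silyl ether: buffered Bu4NF removes the phenolic silyl group quickly at 0 °C, conditions under which the benzoate and the tertiary alcohol should survive.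

Compound list
1 | 4,4-dimethylcyclohex-2-en-1-one | CC1(C)CCC(=O)C=C1 | starting material
2 | 4,4-dimethylcyclohexa-2,5-dien-1-one | CC1(C)C=CC(=O)C=C1 | intermediate
3 | (E)-prop-1-en-1-ylboronic acid | C/C=C/B(O)O | starting material
4 | (S)-4,4-dimethyl-5-[(E)-prop-1-en-1-yl]cyclohex-2-en-1-one | C/C=C/[C@@H]1CC(=O)C=CC1(C)C | intermediate
5 | methyl bromoacetate | COC(=O)CBr | starting material
6 | lithium cross-conjugated dienolate of 4 (not isolated) | C/C=C/[C@@H]1C=C(O[Li])C=CC1(C)C | intermediate
7 | methyl 2-[(1R,6R)-5,5-dimethyl-2-oxo-6-[(E)-prop-1-en-1-yl]cyclohex-3-en-1-yl]acetate | COC(=O)C[C@H]1C(=O)C=CC(C)(C)[C@@H]1/C=C/C | intermediate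
8 | methyl 2-[(1R,6R)-5,5-dimethyl-2-oxo-6-[(E)-prop-1-en-1-yl]cyclohexyl]acetate | COC(=O)C[C@H]1C(=O)CCC(C)(C)[C@@H]1/C=C/C | intermediate
9 | methyl 2-[(1R,7R)-6,6-dimethyl-2-oxo-7-[(E)-prop-1-en-1-yl]-3-(trimethylsilyl)cycloheptyl]acetate, epimers at the silyl carbon (not isolated) | COC(=O)C[C@H]1C(=O)C([Si](C)(C)C)CCC(C)(C)[C@@H]1/C=C/C | intermediate
10 | methyl 2-[(1R,7R)-6,6-dimethyl-2-oxo-7-[(E)-prop-1-en-1-yl]cycloheptyl]acetate | COC(=O)C[C@H]1C(=O)CCCC(C)(C)[C@@H]1/C=C/C | intermediate
11 | secondary ozonide of 10, a 5-methyl-1,2,4-trioxolan-3-yl group in place of the propenyl group (not isolated) | COC(=O)C[C@H]1C(=O)CCCC(C)(C)[C@@H]1C2OC(C)OO2 | intermediate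
12 | methyl 2-[(1R,7R)-7-formyl-6,6-dimethyl-2-oxocycloheptyl]acetate | COC(=O)C[C@H]1C(=O)CCCC(C)(C)[C@@H]1C=O | intermediate
13 | methyl 2-[(1R,7S)-7-[(Z)-2-iodoprop-1-en-1-yl]-6,6-dimethyl-2-oxocycloheptyl]acetate | COC(=O)C[C@H]1C(=O)CCCC(C)(C)[C@@H]1/C=C(/C)I | intermediate
14 | (2R,3S)-2-(2-hydroxyethyl)-3-[(Z)-2-iodoprop-1-en-1-yl]-4,4-dimethylcycloheptan-1-ol, both carbinol epimers | OCC[C@H]1C(O)CCCC(C)(C)[C@@H]1/C=C(/C)I | intermediate
15 | 2-[(1R,7S)-7-[(Z)-2-iodoprop-1-en-1-yl]-6,6-dimethyl-2-oxocycloheptyl]acetaldehyde | O=CC[C@@H]1[C@@H](/C=C(/C)I)C(C)(C)CCCC1=O | intermediate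
16 | vinylchromium dichloride derived from 15, CrCl2 in place of iodine with the alkene geometry retained (not isolated) | O=CC[C@@H]1[C@@H](/C=C(/C)[Cr](Cl)Cl)C(C)(C)CCCC1=O | intermediate
17 | (2S,4aR,9aR)-2-hydroxy-3,5,5-trimethyl-1,2,4a,5,6,7,8,9a-octahydro-9H-benzo[7]annulen-9-one | O[C@H]1C[C@@H]2[C@@H](C=C1C)C(C)(C)CCCC2=O | intermediate
18 | (2S,4aR,9aR)-3,5,5-trimethyl-2-(triethylsilyloxy)-1,2,4a,5,6,7,8,9a-octahydro-9H-benzo[7]annulen-9-one | CC[Si](CC)(CC)O[C@H]1C[C@@H]2[C@@H](C=C1C)C(C)(C)CCCC2=O | intermediate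
19 | (2S,4aR,9R,9aR)-3,5,5,9-tetramethyl-2-(triethylsilyloxy)-2,4a,5,6,7,8,9,9a-octahydro-1H-benzo[7]annulen-9-ol | CC[Si](CC)(CC)O[C@H]1C[C@@H]2[C@@H](C=C1C)C(C)(C)CCC[C@@]2(C)O | intermediate
20 | (2S,4aR,9R,9aR)-3,5,5,9-tetramethyl-2,4a,5,6,7,8,9,9a-octahydro-1H-benzo[7]annulene-2,9-diol | O[C@H]1C[C@@H]2[C@@H](C=C1C)C(C)(C)CCC[C@@]2(C)O | intermediate
21 | isovanillic acid (3-hydroxy-4-methoxybenzoic acid) | COc1ccc(C(=O)O)cc1O | starting material
22 | tert-butyldimethylsilyl 3-(tert-butyldimethylsilyloxy)-4-methoxybenzoate (not isolated) | COc1ccc(C(=O)O[Si](C)(C)C(C)(C)C)cc1O[Si](C)(C)C(C)(C)C | intermediate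
23 | 3-(tert-butyldimethylsilyloxy)-4-methoxybenzoic acid | COc1ccc(C(=O)O)cc1O[Si](C)(C)C(C)(C)C | intermediate
24 | (2R,4aR,9R,9aR)-9-hydroxy-3,5,5,9-tetramethyl-2,4a,5,6,7,8,9,9a-octahydro-1H-benzo[7]annulen-2-yl 3-(tert-butyldimethylsilyloxy)-4-methoxybenzoate | COc1ccc(C(=O)O[C@@H]2C[C@@H]3[C@@H](C=C2C)C(C)(C)CCC[C@@]3(C)O)cc1O[Si](C)(C)C(C)(C)C | intermediate
25 | (2R,4aR,9R,9aR)-9-hydroxy-3,5,5,9-tetramethyl-2,4a,5,6,7,8,9,9a-octahydro-1H-benzo[7]annulen-2-yl 3-hydroxy-4-methoxybenzoate | COc1ccc(C(=O)O[C@@H]2C[C@@H]3[C@@H](C=C2C)C(C)(C)CCC[C@@]3(C)O)cc1O | target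

Total step count: 16. Longest linear sequence: 15 steps (steps 1–13, 15 and 16); step 14 is a one-step side branch.

Steps most likely to fail

Step 10. The aldehyde may be attacked on its other face, so that the pseudo-axial C1 alcohol prevails, or the C–I bond may be reduced before the ring closes. Fallback: accept the other C1 epimer and give up the inversion. Setting out from 15, such a closure gives the (2R,4aR,9aR) hydroxy ketone F1. It is silylated to the triethylsilyl ether F2, methylated at C11 to the tertiary alcohol F3 and desilylated to the (2R,4aR,9R,9aR) diol F4, under the conditions of steps 11–13. Diol F4 is then acylated with acid 23 with retention by a Steglich esterification (DCC, DMAP, CH2Cl2), which comes back to the route at 24.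

Step 12. The methyl group may enter along the equatorial line (poor facial selectivity on the flexible seven-membered ring), or the hindered ketone may be enolised and not alkylated.

Step 7. The iodo ylide may react sluggishly with the hindered, α-branched aldehyde, give poor Z/E control, or epimerise the centre next to the aldehyde. Fallback: set the halo-alkene geometry by a cross-coupling and carry a bromide. Setting out from 12, dibromo-olefination (CBr4, PPh3, CH2Cl2, 0 °C) gives the dibromoalkene F5. A Negishi coupling (MeZnCl, Pd(PPh3)4, THF) replaces only the less hindered bromide trans to the ring and leaves the (Z)-bromoalkene F6. Reduction with i-Bu2AlH gives the diol F7 and Swern oxidation gives the keto aldehyde F8, as in steps 8 and 9. The CrCl2/NiCl2 closure of bromide F8, with a higher NiCl2 loading, comes back to the route at 17.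

Further compounds
F1 | step 10 | (2R,4aR,9aR)-2-hydroxy-3,5,5-trimethyl-1,2,4a,5,6,7,8,9a-octahydro-9H-benzo[7]annulen-9-one | O[C@@H]1C[C@@H]2[C@@H](C=C1C)C(C)(C)CCCC2=O
F2 | step 10 | (2R,4aR,9aR)-3,5,5-trimethyl-2-(triethylsilyloxy)-1,2,4a,5,6,7,8,9a-octahydro-9H-benzo[7]annulen-9-one | CC[Si](CC)(CC)O[C@@H]1C[C@@H]2[C@@H](C=C1C)C(C)(C)CCCC2=O
F3 | step 10 | (2R,4aR,9R,9aR)-3,5,5,9-tetramethyl-2-(triethylsilyloxy)-2,4a,5,6,7,8,9,9a-octahydro-1H-benzo[7]annulen-9-ol | CC[Si](CC)(CC)O[C@@H]1C[C@@H]2[C@@H](C=C1C)C(C)(C)CCC[C@@]2(C)O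
F4 | step 10 | (2R,4aR,9R,9aR)-3,5,5,9-tetramethyl-2,4a,5,6,7,8,9,9a-octahydro-1H-benzo[7]annulene-2,9-diol | O[C@@H]1C[C@@H]2[C@@H](C=C1C)C(C)(C)CCC[C@@]2(C)O
F5 | step 7 | methyl 2-[(1R,7S)-7-(2,2-dibromoethenyl)-6,6-dimethyl-2-oxocycloheptyl]acetate | COC(=O)C[C@H]1C(=O)CCCC(C)(C)[C@@H]1C=C(Br)Br
F6 | step 7 | methyl 2-[(1R,7S)-7-[(Z)-2-bromoprop-1-en-1-yl]-6,6-dimethyl-2-oxocycloheptyl]acetate | COC(=O)C[C@H]1C(=O)CCCC(C)(C)[C@@H]1/C=C(/C)Br
F7 | step 7 | (2R,3S)-3-[(Z)-2-bromoprop-1-en-1-yl]-2-(2-hydroxyethyl)-4,4-dimethylcycloheptan-1-ol, both carbinol epimers | OCC[C@H]1C(O)CCCC(C)(C)[C@@H]1/C=C(/C)Br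
F8 | step 7 | 2-[(1R,7S)-7-[(Z)-2-bromoprop-1-en-1-yl]-6,6-dimethyl-2-oxocycloheptyl]acetaldehyde | O=CC[C@@H]1[C@@H](/C=C(/C)Br)C(C)(C)CCCC1=O
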